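**Retrosynthetic overview**

- The plan rests on one feature: ring B (C3a–C4–C5–C6–C7–C7a) is a dearomatised 2,6-dimethoxyphenol whose allyl-bearing C3a lies para to the C6 oxygen and next to the O1-bearing C7a, and C3 is benzylic to a 4-oxygenated aryl ring (ring C), so it can be the terminus of a para-quinone methide.
- Target 24 ⇐ C5 equilibration ⇐ conjugate reduction of C4=C5 ⇐ O-methylation ⇐ dienone 20.
- 20 ⇐ closure of ring A (bond C3–C3a) by attack of the ring B phenol, through C3a, on the quinone methide from diaryl-ether carbinol 18.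
- 18 ⇐ aldehyde 13 + aryllithium 16 (bond C3–ring C); 13 ⇐ ester 12 ⇐ Mitsunobu union of phenol 10 with ethyl (S)-lactate (bond O1–C2, inversion fixes C2).
- 10 ⇐ Claisen rearrangement of allyl ether 8, made from 2,6-dimethoxyphenol; rings B and C are bought as arenes, and ring A is the only ring formed, last.

Key step: step 11

Assumption: carbinols 17 and 18 are made and used as mixtures of C1 epimers because step 11 ionises that centre, and both phenols travel as triisopropylsilyl ethers so that buffered fluoride can free them beside the allyl group and the acid-labile carbinol.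

**Route**

Step 1
Reactants: 1 2,6-dimethoxyphenol
Product: 2 (2,6-dimethoxyphenoxy)triisopropylsilane
Conditions: i-Pr3SiOTf, 2,6-lutidine, CH2Cl2, 0 °C → rt
Reagents that add atoms: triisopropylsilyl trifluoromethanesulfonate, CC(C)[Si](C(C)C)(C(C)C)OS(=O)(=O)C(F)(F)F
Why: O-Silylation of a hindered phenol with a silyl triflate; the triisopropylsilyl ether flanked by two methoxy groups should withstand carbonate, organolithium reagents and the Claisen temperature and leave only with fluoride.

Step 2
Reactants: 2 (2,6-dimethoxyphenoxy)triisopropylsilane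
Product: 3 (3-bromo-2,6-dimethoxyphenoxy)triisopropylsilane
Conditions: NBS (1.0 equiv), MeCN, 0 °C → rt
Reagents that add atoms: N-bromosuccinimide, O=C1CCC(=O)N1Br
Why: Electrophilic aromatic bromination at C3, which is ortho to one methoxy group and para to the other, while the twisted silyloxy group activates C4 only weakly, the same preference that sends 1,2,3-trimethoxybenzene to its 4-bromide.

Step 3
Reactants: 3 (3-bromo-2,6-dimethoxyphenoxy)triisopropylsilane
Product: 6 2,4-dimethoxy-3-(triisopropylsilyloxy)phenol, via aryllithium 4 (not isolated), via dimethyl arylboronate 5 (not isolated)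
Conditions: n-BuLi, THF, −78 °C; B(OMe)3, −78 °C → rt; AcOH, 30% aq. H2O2, 0 °C → rt
Reagents that add atoms: hydrogen peroxide, OO (the phenolic oxygen); trimethyl borate, COB(OC)OC (boron and methoxy groups of 5 only)
Why: Bromine–lithium exchange, borylation and oxidative 1,2-shift of the aryl group from boron to oxygen turn the bromide into a phenol under conditions that leave the silyl ether alone.

Step 4
Reactants: 6 2,4-dimethoxy-3-(triisopropylsilyloxy)phenol; 7 allyl bromide
Product: 8 [3-(allyloxy)-2,6-dimethoxyphenoxy]triisopropylsilane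
Conditions: K2CO3, acetone, reflux
Reagents that add atoms: none
Why: Williamson ether synthesis on the only free phenol; the silyl ether is meta to the phenoxide and cannot migrate to it.

Step 5
Reactants: 8 [3-(allyloxy)-2,6-dimethoxyphenoxy]triisopropylsilane
Product: 10 6-allyl-2,4-dimethoxy-3-(triisopropylsilyloxy)phenol, via Claisen dienone 9 (not isolated)
Conditions: PhNEt2, 190 °C
Reagents that add atoms: none
Why: Aromatic Claisen rearrangement, a [3,3]-sigmatropic shift to C6, the only open ortho position (C2 carries methoxy), followed by tautomerisation of the dienone to the phenol.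

Step 6
Reactants: 10 6-allyl-2,4-dimethoxy-3-(triisopropylsilyloxy)phenol; 11 ethyl (S)-lactate
Product: 12 ethyl (2R)-2-[6-allyl-2,4-dimethoxy-3-(triisopropylsilyloxy)phenoxy]propanoate
Conditions: PPh3, DIAD, THF, 0 °C → rt
Reagents that add atoms: none
Why: Mitsunobu reaction, in which the phenol displaces the activated lactate hydroxyl by SN2 with inversion, so (S)-lactate gives the (R)-aryloxypropanoate and fixes C2 of the target.

Step 7
Reactants: 12 ethyl (2R)-2-[6-allyl-2,4-dimethoxy-3-(triisopropylsilyloxy)phenoxy]propanoate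
Product: 13 (2R)-2-[6-allyl-2,4-dimethoxy-3-(triisopropylsilyloxy)phenoxy]propanal
Conditions: i-Bu2AlH (1.1 equiv), CH2Cl2, −78 °C; MeOH, then aq. KNaC4H4O6
Reagents that add atoms: none
Why: Partial reduction of an α-aryloxy ester, whose chelated aluminium hemiacetal should persist at −78 °C until work-up, so the aldehyde is released without over-reduction and without touching the α-stereocentre.

Step 8
Reactants: 14 4-bromo-2,6-dimethoxyphenol
Product: 15 (4-bromo-2,6-dimethoxyphenoxy)triisopropylsilane
Conditions: i-Pr3SiOTf, 2,6-lutidine, CH2Cl2, 0 °C → rt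
Reagents that add atoms: triisopropylsilyl trifluoromethanesulfonate, CC(C)[Si](C(C)C)(C(C)C)OS(=O)(=O)C(F)(F)F
Why: O-Silylation masks the acidic phenol so that bromine–lithium exchange becomes possible.

Step 9
Reactants: 15 (4-bromo-2,6-dimethoxyphenoxy)triisopropylsilane; 13 (2R)-2-[6-allyl-2,4-dimethoxy-3-(triisopropylsilyloxy)phenoxy]propanal
Product: 17 (1RS,2R)-2-[6-allyl-2,4-dimethoxy-3-(triisopropylsilyloxy)phenoxy]-1-[3,5-dimethoxy-4-(triisopropylsilyloxy)phenyl]propan-1-ol, via aryllithium 16 (not isolated)
Conditions: 15, n-BuLi, THF, −78 °C; then 13, −78 °C; H2O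
Reagents that add atoms: none
Why: Bromine–lithium exchange and 1,2-addition of the aryllithium to the aldehyde, which at −78 °C should outrun enolisation so that C2 stays (R); both carbinol epimers are expected and both serve.

Step 10
Reactants: 17 (1RS,2R)-2-[6-allyl-2,4-dimethoxy-3-(triisopropylsilyloxy)phenoxy]-1-[3,5-dimethoxy-4-(triisopropylsilyloxy)phenyl]propan-1-ol
Product: 18 (1RS,2R)-2-(6-allyl-3-hydroxy-2,4-dimethoxyphenoxy)-1-(4-hydroxy-3,5-dimethoxyphenyl)propan-1-ol
Conditions: Bu4NF, AcOH, THF, 0 °C
Reagents that add atoms: none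
Why: Fluoride desilylation buffered with acetic acid frees both phenols under near-neutral conditions in which the 4-hydroxybenzylic alcohol should neither ionise nor eliminate.

Step 11
Reactants: 18 (1RS,2R)-2-(6-allyl-3-hydroxy-2,4-dimethoxyphenoxy)-1-(4-hydroxy-3,5-dimethoxyphenyl)propan-1-ol
Product: 20 (2R,3S,3aR)-3a-allyl-3-(4-hydroxy-3,5-dimethoxyphenyl)-5,7-dimethoxy-2-methyl-3,3a-dihydrobenzofuran-6(2H)-one, via quinone methide 19 (not isolated)
Conditions: CF3CO2H (10 mol %), (CF3)2CHOH, 0.01 M, 0 °C → rt
Reagents that add atoms: none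
Why: Acid in hexafluoroisopropanol ionises the 4-hydroxybenzylic alcohol of either C1 epimer to the protonated para-quinone methide 19, ring B attacks the methide carbon C3 through C3a as the vinylogous enol of its C6 hydroxyl, and loss of that proton leaves the cross-conjugated dienone; the closest known reaction type is the intramolecular Friedel–Crafts-type trapping of para-quinone methides by phenols with dearomatisation. Ring A closes 5-exo-trig on the exocyclic methide bond, the attacking C3a=C4 π bond staying outside the new ring. C3 is set by C2: allylic 1,3-strain holds C2–H near the methide plane, the tether oxygen O1 on the face that is attacked and the methyl group on the far face, so the aryl group should end trans to the methyl. C3a is set by which face of ring B meets C3; if ring C points away from ring B, only C3–H and the C2 methyl lie over ring B, the allyl group bends to the opposite face and ends cis to the aryl group, whereas a stacked approach of the two rings would give the C3a epimer, so this is the least secure element and relies in part on the closure being reversible under the acid. Regioselectivity is needed between C3a and C7, which both flank C7a and would both close a five-membered ring; C3a is para to the C6 hydroxyl and carries carbon, while ipso attack at the methoxy-bearing C7 would give the less stable linearly conjugated dienone, which should revert. Chemoselectivity over loss of the C2 proton (enol ether formation and ether cleavage) and over intermolecular capture is sought through high dilution, low temperature and a non-nucleophilic ionising solvent.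

Step 12
Reactants: 20 (2R,3S,3aR)-3a-allyl-3-(4-hydroxy-3,5-dimethoxyphenyl)-5,7-dimethoxy-2-methyl-3,3a-dihydrobenzofuran-6(2H)-one
Product: 21 (2R,3S,3aR)-3a-allyl-5,7-dimethoxy-2-methyl-3-(3,4,5-trimethoxyphenyl)-3,3a-dihydrobenzofuran-6(2H)-one
Conditions: MeI, K2CO3, acetone, rt
Reagents that add atoms: iodomethane, CI
Why: Williamson O-methylation of the only phenol; the dienone has no enolisable hydrogen (C3a is quaternary), so carbonate should do nothing else.

Step 13
Reactants: 21 (2R,3S,3aR)-3a-allyl-5,7-dimethoxy-2-methyl-3-(3,4,5-trimethoxyphenyl)-3,3a-dihydrobenzofuran-6(2H)-one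
Product: 23 (2R,3S,3aS,5RS)-3a-allyl-5,7-dimethoxy-2-methyl-3-(3,4,5-trimethoxyphenyl)-3,3a,4,5-tetrahydrobenzofuran-6(2H)-one, via copper enolate 22 (not isolated)
Conditions: [(Ph3P)CuH]6 (0.4 equiv), H2O (3 equiv), toluene, rt
Reagents that add atoms: none
Why: Copper hydride conjugate reduction delivers hydride to C4, the β-carbon of the C4=C5–C6=O enone, while C7=C7a is a tetrasubstituted vinylogous ester with O1 on its β-carbon and the isolated allyl alkene is inert to this reagent; water protonates the enolate at C5 from either face, and the C3a descriptor changes from R to S only because C4 loses rank on saturation.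

Step 14
Reactants: 23 (2R,3S,3aS,5RS)-3a-allyl-5,7-dimethoxy-2-methyl-3-(3,4,5-trimethoxyphenyl)-3,3a,4,5-tetrahydrobenzofuran-6(2H)-one
Product: 24 (2R,3S,3aS,5S)-3a-allyl-5,7-dimethoxy-2-methyl-3-(3,4,5-trimethoxyphenyl)-3,3a,4,5-tetrahydrobenzofuran-6(2H)-one (CNP0136253.1)
Conditions: K2CO3 (0.2 equiv), MeOH, rt
Reagents that add atoms: none
Why: Base-mediated epimerisation through the C5–C6 enolate should favour the (5S) epimer, whose methoxy group is equatorial and anti to the pseudo-axial C3a allyl group, whereas the (5R) epimer has a 1,3-diaxial contact; C2, C3 and C3a carry no acidic hydrogen and stay fixed.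

**Compound list**

1 | 2,6-dimethoxyphenol | COc1cccc(OC)c1O | starting material
2 | (2,6-dimethoxyphenoxy)triisopropylsilane | COc1cccc(OC)c1O[Si](C(C)C)(C(C)C)C(C)C | intermediate
3 | (3-bromo-2,6-dimethoxyphenoxy)triisopropylsilane | COc1ccc(Br)c(OC)c1O[Si](C(C)C)(C(C)C)C(C)C | intermediate
4 | [2,4-dimethoxy-3-(triisopropylsilyloxy)phenyl]lithium | [Li]c1ccc(OC)c(O[Si](C(C)C)(C(C)C)C(C)C)c1OC | intermediate (not isolated)
5 | dimethyl [2,4-dimethoxy-3-(triisopropylsilyloxy)phenyl]boronate | COB(OC)c1ccc(OC)c(O[Si](C(C)C)(C(C)C)C(C)C)c1OC | intermediate (not isolated)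
6 | 2,4-dimethoxy-3-(triisopropylsilyloxy)phenol | COc1ccc(O)c(OC)c1O[Si](C(C)C)(C(C)C)C(C)C | intermediate
7 | allyl bromide | C=CCBr | starting material
8 | [3-(allyloxy)-2,6-dimethoxyphenoxy]triisopropylsilane | C=CCOc1ccc(OC)c(O[Si](C(C)C)(C(C)C)C(C)C)c1OC | intermediate
9 | 6-allyl-2,4-dimethoxy-3-(triisopropylsilyloxy)cyclohexa-2,4-dien-1-one (racemic at C6) | C=CCC1C=C(OC)C(O[Si](C(C)C)(C(C)C)C(C)C)=C(OC)C1=O | intermediate (not isolated)
10 | 6-allyl-2,4-dimethoxy-3-(triisopropylsilyloxy)phenol | C=CCc1cc(OC)c(O[Si](C(C)C)(C(C)C)C(C)C)c(OC)c1O | intermediate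
11 | ethyl (S)-lactate | C[C@H](O)C(=O)OCC | starting material
12 | ethyl (2R)-2-[6-allyl-2,4-dimethoxy-3-(triisopropylsilyloxy)phenoxy]propanoate | C=CCc1cc(OC)c(O[Si](C(C)C)(C(C)C)C(C)C)c(OC)c1O[C@H](C)C(=O)OCC | intermediate
13 | (2R)-2-[6-allyl-2,4-dimethoxy-3-(triisopropylsilyloxy)phenoxy]propanal | C=CCc1cc(OC)c(O[Si](C(C)C)(C(C)C)C(C)C)c(OC)c1O[C@H](C)C=O | intermediate
14 | 4-bromo-2,6-dimethoxyphenol | COc1cc(Br)cc(OC)c1O | starting material
15 | (4-bromo-2,6-dimethoxyphenoxy)triisopropylsilane | COc1cc(Br)cc(OC)c1O[Si](C(C)C)(C(C)C)C(C)C | intermediate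
16 | [3,5-dimethoxy-4-(triisopropylsilyloxy)phenyl]lithium | [Li]c1cc(OC)c(O[Si](C(C)C)(C(C)C)C(C)C)c(OC)c1 | intermediate (not isolated)
17 | (1RS,2R)-2-[6-allyl-2,4-dimethoxy-3-(triisopropylsilyloxy)phenoxy]-1-[3,5-dimethoxy-4-(triisopropylsilyloxy)phenyl]propan-1-ol (both C1 epimers) | C=CCc1cc(OC)c(O[Si](C(C)C)(C(C)C)C(C)C)c(OC)c1O[C@H](C)C(O)c1cc(OC)c(O[Si](C(C)C)(C(C)C)C(C)C)c(OC)c1 | intermediate
18 | (1RS,2R)-2-(6-allyl-3-hydroxy-2,4-dimethoxyphenoxy)-1-(4-hydroxy-3,5-dimethoxyphenyl)propan-1-ol (both C1 epimers) | C=CCc1cc(OC)c(O)c(OC)c1O[C@H](C)C(O)c1cc(OC)c(O)c(OC)c1 | intermediate (key-step precursor)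
19 | 4-[(2R)-2-(6-allyl-3-hydroxy-2,4-dimethoxyphenoxy)propylidene]-2,6-dimethoxycyclohexa-2,5-dien-1-one | C=CCc1cc(OC)c(O)c(OC)c1O[C@H](C)C=C1C=C(OC)C(=O)C(OC)=C1 | intermediate (not isolated)
20 | (2R,3S,3aR)-3a-allyl-3-(4-hydroxy-3,5-dimethoxyphenyl)-5,7-dimethoxy-2-methyl-3,3a-dihydrobenzofuran-6(2H)-one (aryl trans to methyl, cis to allyl) | C=CC[C@@]12C=C(OC)C(=O)C(OC)=C1O[C@H](C)[C@H]2c1cc(OC)c(O)c(OC)c1 | intermediate (key-step product)
21 | (2R,3S,3aR)-3a-allyl-5,7-dimethoxy-2-methyl-3-(3,4,5-trimethoxyphenyl)-3,3a-dihydrobenzofuran-6(2H)-one | C=CC[C@@]12C=C(OC)C(=O)C(OC)=C1O[C@H](C)[C@H]2c1cc(OC)c(OC)c(OC)c1 | intermediate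
22 | copper enolate of 23 at C5–C6 (monovalent copper; phosphine ligands not drawn) | C=CC[C@@]12CC(OC)=C(O[Cu])C(OC)=C1O[C@H](C)[C@H]2c1cc(OC)c(OC)c(OC)c1 | intermediate (not isolated)
23 | (2R,3S,3aS,5RS)-3a-allyl-5,7-dimethoxy-2-methyl-3-(3,4,5-trimethoxyphenyl)-3,3a,4,5-tetrahydrobenzofuran-6(2H)-one (both C5 epimers) | C=CC[C@@]12CC(OC)C(=O)C(OC)=C1O[C@H](C)[C@H]2c1cc(OC)c(OC)c(OC)c1 | intermediate
24 | (2R,3S,3aS,5S)-3a-allyl-5,7-dimethoxy-2-methyl-3-(3,4,5-trimethoxyphenyl)-3,3a,4,5-tetrahydrobenzofuran-6(2H)-one | C=CC[C@@]12C[C@H](OC)C(=O)C(OC)=C1O[C@H](C)[C@H]2c1cc(OC)c(OC)c(OC)c1 | target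

**Step count and risks**

Total step count: 14. Longest linear sequence: 13 (steps 1–7 and 9–14; step 8 is the side branch).

Steps most likely to fail:

1. Step 11. Three processes may go wrong:
   - Ring B may meet the methide carbon with the other face, giving the C3a epimer.
   - The cation may lose the C2 proton, which leads to an enol ether and cleavage of the aryl ether.
   - The C7 methoxy oxygen may capture the cation, with demethylation to a 1,4-benzodioxane.

   The fallback separates ionisation from bond formation and sets out from 18. Me3SiBr in CH2Cl2 at 0 °C should exchange the benzylic hydroxyl for bromide and give 4-[(2R)-2-(6-allyl-3-hydroxy-2,4-dimethoxyphenoxy)-1-bromopropyl]-2,6-dimethoxyphenol F1. Shaking its solution with aq. NaHCO3 should remove HBr and deliver quinone methide 19 as a discrete neutral species. A catalytic Lewis acid, Sc(OTf)3 at −78 °C in CH2Cl2, would then bring about the 1,6-addition of ring B to it under aprotic, kinetic conditions. This path comes back to the route at 20, and any C3a epimer could be returned to 19 by brief acid treatment.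

2. Step 13. Hydride transfer to C4, which is next to the quaternary C3a and is part of an enol ether, may be slow, so that reduction stalls or the C6 carbonyl is attacked. The fallback sets out from 21 and uses an anionic hydride in place of copper hydride. Li[HB(s-Bu)3] in THF at −78 °C should add hydride to C4 and form the lithium enolate of 23 at C5–C6 F2. Its protonation with water returns to the route at 23.

3. Step 9. The aryllithium may enolise aldehyde 13 instead of adding to it, which would erode the C2 configuration. The fallback sets out from 12 and avoids the aldehyde. MeNH(OMe)·HCl and i-PrMgCl in THF at −20 °C should give (2R)-2-[6-allyl-2,4-dimethoxy-3-(triisopropylsilyloxy)phenoxy]-N-methoxy-N-methylpropanamide F3. Aryllithium 16 at −78 °C should add once to it and give (2R)-2-[6-allyl-2,4-dimethoxy-3-(triisopropylsilyloxy)phenoxy]-1-[3,5-dimethoxy-4-(triisopropylsilyloxy)phenyl]propan-1-one F4. NaBH4 in MeOH at −20 °C would reduce the ketone and come back to the route at 17.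

**Further compounds**

F1 | step 11 | 4-[(2R)-2-(6-allyl-3-hydroxy-2,4-dimethoxyphenoxy)-1-bromopropyl]-2,6-dimethoxyphenol (both C1 epimers) | C=CCc1cc(OC)c(O)c(OC)c1O[C@H](C)C(Br)c1cc(OC)c(O)c(OC)c1
F2 | step 13 | lithium enolate of 23 at C5–C6 | C=CC[C@@]12CC(OC)=C(O[Li])C(OC)=C1O[C@H](C)[C@H]2c1cc(OC)c(OC)c(OC)c1
F3 | step 9 | (2R)-2-[6-allyl-2,4-dimethoxy-3-(triisopropylsilyloxy)phenoxy]-N-methoxy-N-methylpropanamide | C=CCc1cc(OC)c(O[Si](C(C)C)(C(C)C)C(C)C)c(OC)c1O[C@H](C)C(=O)N(C)OC
F4 | step 9 | (2R)-2-[6-allyl-2,4-dimethoxy-3-(triisopropylsilyloxy)phenoxy]-1-[3,5-dimethoxy-4-(triisopropylsilyloxy)phenyl]propan-1-one | C=CCc1cc(OC)c(O[Si](C(C)C)(C(C)C)C(C)C)c(OC)c1O[C@H](C)C(=O)c1cc(OC)c(O[Si](C(C)C)(C(C)C)C(C)C)c(OC)c1
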